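(The readings are calculated from invented constants; noise was put on by code.)

| flask | starting material | gas phase | remark | time |
|---|---|---|---|---|
| violet | 2.5 × 10⁻⁴ M | 0.20 mM (held) | run made earlier |  |
| ochre | 3.8 × 10⁻⁴ M | 0.20 mM (held) | run made earlier |  |
| flask | 5.0 × 10⁻⁴ M | 0.20 mM (held) |  | 2.0 min |

| run | time / min | over-reacted product / % | target / % | starting material / % |
|---|---|---|---|---|
| violet | 0.167 | 2.0 | 14.1 | 83.7 |
| violet | 0.500 | 23.5 | 25.4 | 50.3 |
| violet | 0.833 | 49.3 | 21.8 | 30.1 |
| violet | 1.33 | 76.1 | 12.1 | 13.2 |
| violet | 2.00 | 92.6 | 3.9 | 4.3 |
| violet | 2.50 | 97.6 | 1.1 | 1.5 |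
| ochre | 0.167 | 3.0 | 12.9 | 84.4 |
| ochre | 0.500 | 19.4 | 26.5 | 53.3 |
| ochre | 0.833 | 40.7 | 26.6 | 32.6 |
| ochre | 1.33 | 70.4 | 14.8 | 15.5 |
| ochre | 2.00 | 90.4 | 5.0 | 3.9 |
| ochre | 2.50 | 96.0 | 2.1 | 1.1 |

(each reading ± 0.5 percentage points)

- the analysis behind the earlier runs scatters by 0.5 percentage points, standard deviation
- at the start none of the gas phase is in solution
- a reading or a percentage of target counts all its forms, free or not

1. the species that holds most of what was charged as starting material, at 2.0 min (target / starting material / over-reacted product)
2. the largest share itself, whichever of these holds it, in percent of the starting material charged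

1. The constants we can read first are the time constants of the two runs. Between 0.500 min and 1.33 min, c(starting material) falls roughly as a pseudo-first-order decay, and we take its decay constant as the clock of a run. Violet reads 1.61 min⁻¹ and ochre 1.49 min⁻¹, each with the scatter of 0.5 percentage points in it.

2. Ochre looks nearly the same as violet. But it charges more starting material on the same held gas, and its clock is slower. So at 2.00 min ochre reads 90.4% over-reacted product, less than violet's 92.6%.

3. A straight line in the charge through both clocks gives the flask 1.37 min⁻¹. The ratio comes to 0.852. This is the clock ratio: a run's decay constant divided by violet's.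

4. So we reckon that the flask at 2.0 min stands where violet stood at 1.70 min. Between violet's readings that gives 85.3% over-reacted product.

5. The forecast names over-reacted product at 87%, a little above our figure. Its ground: “dissolved gas is drawn down by reaction, so supply is starting to limit the rate”.

6. The flask gives over-reacted product at 84.9%, with target at 9.41% and starting material at 5.73%.

    gas phase ⇌ dissolved gas, rate k1*(csat - [dissolved gas]) (kL = 0.131 s⁻¹)
    starting material + dissolved gas → target (k = 278 L mol⁻¹ s⁻¹)
    dissolved gas + target → over-reacted product (k = 540 L mol⁻¹ s⁻¹)
    crystals ⇌ target, rate k4*(cs4 - [target]) while solid is left; crystals form when [target] > cs4 (solubility = 0.0820 mM, k = 6.70 s⁻¹)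
    2 dissolved gas → homo dimer (k = 443 L mol⁻¹ s⁻¹)

The flask has homo dimer, which the forecast's number does not hold. Its step took gas, a turnover of 79.9% of the charge. Without that step the flask reads 96.7% over-reacted product against 84.9%, a part of the slowing, and the same species still holds most. The resistance on the way from gas phase to dissolved gas and the reading at this time, not ten times later, act together on the same figure: without the resistance the flask reads 99.7%, and at 20.0 min it reads 100%. The step moves the shown readings by 15 times their scatter, so the clock ratio 0.852 already carries it. A neighbour flask charged with 2.0 × 10⁻⁴ M gets the ratio 1.03, which puts it at violet's 2.06 min and at a reckoned 93.2%; that neighbour itself ends at 92.8%.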